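**Plan**

1. Retrosynthesis: the formyl group is traced back to a methyl ester, and the pyrrole is then cut at C2–C3 and C4–C5 and at the C5=N bond of an imine formed from a C20 trienal and glycine methyl ester.
2. Enabling feature: pyrrole C3 and C4 are bare CH carbons, so both ring C–C bonds can be supplied by a two-carbon acetylene equivalent, (E)-1,2-bis(phenylsulfonyl)ethene, adding across an azomethine ylide that spans C2–N1–C5.
3. Forward order: acid to alcohol to aldehyde to glycinate imine; a silver-catalysed [3+2] cycloaddition closes the only ring as a pyrrolidine; base removes two sulfinates to give the pyrrole; the ester is then taken to the aldehyde through the carbinol.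
4. Stereochemistry: the three Z alkenes are bought with the C20 acid and are never exposed to oxidants, strong base with heat, or hydrogenation; the four sp3 centres of the cycloadduct are transient and disappear on aromatisation, and the target has no stereocentre.

Key step: step 4

Remark: the cycloadduct is assumed to form as a racemate. Its relative configuration is drawn for the expected 2,5-cis, 3,4-trans isomer and is immaterial, since every diastereomer converges on the same pyrrole.

**Route**

Step 1
Reactants: 1 (11Z,14Z,17Z)-icosa-11,14,17-trienoic acid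
Product: 2 (11Z,14Z,17Z)-icosa-11,14,17-trien-1-ol
Conditions: LiAlH4 (1.5 equiv), THF, 0 °C to rt; aq. NaOH work-up
Reagents that add atoms: none
Why: Hydride reduction of a carboxylic acid to the primary alcohol should be clean because isolated Z alkenes are inert to LiAlH4, so the skipped triene passes unchanged and no stereocentre is formed.

Step 2
Reactants: 2 (11Z,14Z,17Z)-icosa-11,14,17-trien-1-ol
Product: 3 (11Z,14Z,17Z)-icosa-11,14,17-trienal
Conditions: Dess–Martin periodinane (1.2 equiv), CH2Cl2, 0 °C to rt, argon
Reagents that add atoms: none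
Why: Dess–Martin oxidation stops at the aldehyde under near-neutral, non-radical conditions that should leave the bis-allylic CH2 groups and the Z geometry untouched.

Step 3
Reactants: 3 (11Z,14Z,17Z)-icosa-11,14,17-trienal; 4 glycine methyl ester hydrochloride (0.95 equiv)
Product: 5 methyl N-[(1E,11Z,14Z,17Z)-icosa-11,14,17-trien-1-ylidene]glycinate
Conditions: Et3N (1.0 equiv), MgSO4, CH2Cl2, 0 °C, argon; filter, concentrate cold, use crude at once
Reagents that add atoms: none
Why: Imine condensation of the liberated primary amine with the aldehyde, driven by MgSO4 as water scavenger, should give the E-aldimine, and the slight excess of aldehyde ensures that no free primary amine is carried on to attack the dipolarophile.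

Step 4
Reactants: 5 methyl N-[(1E,11Z,14Z,17Z)-icosa-11,14,17-trien-1-ylidene]glycinate; 6 (E)-1,2-bis(phenylsulfonyl)ethene (1.05 equiv)
Product: 8 methyl (2S*,3S*,4S*,5R*)-5-[(10Z,13Z,16Z)-nonadeca-10,13,16-trien-1-yl]-3,4-bis(phenylsulfonyl)pyrrolidine-2-carboxylate (racemic; 2,5-cis; 3,4-trans), via silver azomethine ylide 7 (not isolated)
Conditions: AgOAc (10 mol %), PPh3 (10 mol %, premixed with the silver salt), Et3N (15 mol %), THF, −20 to 0 °C, dark, argon
Reagents that add atoms: none
Why: AgOAc binds the imine nitrogen and the ester carbonyl of 5, which acidifies only the glycine CH2, so Et3N or acetate removes that proton to give the W-shaped N,O-chelated metallo-ylide 7; this adds across the strongly electron-poor alkene 6 to form C2–C3 and C4–C5, and proton return from Et3NH+ releases pyrrolidine 8 and the catalyst. The closest known reaction type is the 1,3-dipolar cycloaddition of glycinate aldimines with 1,2-bis(sulfonyl)ethenes as acetylene equivalents under catalysis by monovalent silver or monovalent copper, of which an n-alkyl aldimine is simply a less common substrate. The pyrrolidine ring closes by an intermolecular suprafacial [3+2] (π4s+π2s) addition that makes two C–C bonds at once (if the event is stepwise on silver, a Michael addition at C2–C3 is followed by a 5-endo-trig Mannich closure at C4–C5 with the same outcome). C2 and C5 should be cis because the chelated dipole holds the ester and the chain both outward (E-imine, W geometry), C3 and C4 should be trans because the E geometry of 6 is transferred stereospecifically, and the relation between the two pairs depends only on which sulfonyl group lies endo to silver; the adduct is racemic. The selectivity needed is deprotonation at the glycine carbon and capture of the ylide before the imine can tautomerise to its enamine, which chelation, sub-ambient temperature, catalytic base and the very electrophilic dipolarophile should secure, while the symmetrical dipolarophile removes any regiochemical question and the unactivated Z alkenes of the chain do not act as dipolarophiles. All four new centres are erased in step 5, so neither diastereo- nor enantiocontrol has to be complete.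

Step 5
Reactants: 8 methyl (2S*,3S*,4S*,5R*)-5-[(10Z,13Z,16Z)-nonadeca-10,13,16-trien-1-yl]-3,4-bis(phenylsulfonyl)pyrrolidine-2-carboxylate
Product: 10 methyl 5-[(10Z,13Z,16Z)-nonadeca-10,13,16-trien-1-yl]-1H-pyrrole-2-carboxylate, via monosulfonyl 2-pyrroline 9 (not isolated)
Conditions: DBU (4 equiv), THF, 0 °C to rt, argon
Reagents that add atoms: none
Why: DBU removes the acidic C2–H next to the ester and expels the C3 sulfinate (E1cB elimination) to give 9, whose enamine nitrogen then drives loss of the allylic C4 sulfinate and of the C5 proton, so two eliminations should deliver the aromatic 1H-pyrrole without any oxidant, erase all four stereocentres and leave the skipped triene unisomerised at room temperature.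

Step 6
Reactants: 10 methyl 5-[(10Z,13Z,16Z)-nonadeca-10,13,16-trien-1-yl]-1H-pyrrole-2-carboxylate
Product: 11 {5-[(10Z,13Z,16Z)-nonadeca-10,13,16-trien-1-yl]-1H-pyrrol-2-yl}methanol
Conditions: iBu2AlH (3.5 equiv), CH2Cl2, −78 to −20 °C; aq. KNaC4H4O6 (potassium sodium tartrate) work-up, kept cold; crude used at once
Reagents that add atoms: none
Why: Ester reduction by iBu2AlH (one equivalent is consumed by the pyrrole N–H) should stop at the carbinol at low temperature, the non-acidic work-up and immediate use guard the labile 2-(hydroxymethyl)pyrrole against azafulvene formation, and the alkenes are not hydroaluminated below room temperature.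

Step 7
Reactants: 11 {5-[(10Z,13Z,16Z)-nonadeca-10,13,16-trien-1-yl]-1H-pyrrol-2-yl}methanol
Product: 12 5-[(10Z,13Z,16Z)-nonadeca-10,13,16-trien-1-yl]-1H-pyrrole-2-carbaldehyde (mycalazal 20)
Conditions: activated MnO2 (15 equiv), CH2Cl2, rt, argon
Reagents that add atoms: none
Why: MnO2 oxidation of the electron-rich pyrrolylmethanol (a benzylic-type carbinol) should stop at the aldehyde, a vinylogous formamide that resists over-oxidation, and MnO2 does not attack isolated alkenes or bis-allylic CH2 groups.

**Compound list**

1 | (11Z,14Z,17Z)-icosa-11,14,17-trienoic acid | CC/C=C\C/C=C\C/C=C\CCCCCCCCCC(=O)O | starting material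
2 | (11Z,14Z,17Z)-icosa-11,14,17-trien-1-ol | CC/C=C\C/C=C\C/C=C\CCCCCCCCCCO | intermediate
3 | (11Z,14Z,17Z)-icosa-11,14,17-trienal | CC/C=C\C/C=C\C/C=C\CCCCCCCCCC=O | intermediate
4 | glycine methyl ester hydrochloride | COC(=O)CN.Cl | starting material
5 | methyl N-[(1E,11Z,14Z,17Z)-icosa-11,14,17-trien-1-ylidene]glycinate | COC(=O)C/N=C/CCCCCCCCC/C=C\C/C=C\C/C=C\CC | intermediate
6 | (E)-1,2-bis(phenylsulfonyl)ethene | O=S(=O)(/C=C/S(=O)(=O)c1ccccc1)c1ccccc1 | starting material
7 | silver azomethine ylide of 5 (N,O-chelate, drawn as its silver enolate form, phosphine on silver omitted; formed in the flask, not isolated) | [Ag]O/C(OC)=C\N=C\CCCCCCCCC/C=C\C/C=C\C/C=C\CC | intermediate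
8 | methyl (2S*,3S*,4S*,5R*)-5-[(10Z,13Z,16Z)-nonadeca-10,13,16-trien-1-yl]-3,4-bis(phenylsulfonyl)pyrrolidine-2-carboxylate (racemic; 2,5-cis; 3,4-trans; one enantiomer drawn) | COC(=O)[C@@H]1N[C@H](CCCCCCCCC/C=C\C/C=C\C/C=C\CC)[C@H](S(=O)(=O)c2ccccc2)[C@H]1S(=O)(=O)c3ccccc3 | intermediate
9 | methyl (4R*,5R*)-5-[(10Z,13Z,16Z)-nonadeca-10,13,16-trien-1-yl]-4-(phenylsulfonyl)-4,5-dihydro-1H-pyrrole-2-carboxylate (racemic; 4,5-cis; formed in the flask, not isolated) | COC(=O)C1=C[C@@H](S(=O)(=O)c2ccccc2)[C@@H](CCCCCCCCC/C=C\C/C=C\C/C=C\CC)N1 | intermediate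
10 | methyl 5-[(10Z,13Z,16Z)-nonadeca-10,13,16-trien-1-yl]-1H-pyrrole-2-carboxylate | CC/C=C\C/C=C\C/C=C\CCCCCCCCCc1ccc(C(=O)OC)[nH]1 | intermediate
11 | {5-[(10Z,13Z,16Z)-nonadeca-10,13,16-trien-1-yl]-1H-pyrrol-2-yl}methanol | CC/C=C\C/C=C\C/C=C\CCCCCCCCCc1ccc(CO)[nH]1 | intermediate
12 | 5-[(10Z,13Z,16Z)-nonadeca-10,13,16-trien-1-yl]-1H-pyrrole-2-carbaldehyde (mycalazal 20) | CC/C=C\C/C=C\C/C=C\CCCCCCCCCc1ccc(C=O)[nH]1 | target

**Step count**

Total steps: 7. Longest linear sequence: 7 steps (1 to 12).

**Steps most likely to fail**

Step 4. The n-alkyl aldimine may tautomerise to its enamine and self-condense faster than the ylide forms, and amines present (Et3N, traces of glycinate, the product N–H) may consume the dipolarophile by conjugate addition. The fallback gives up the cycloaddition for a Paal–Knorr ring synthesis; it sets out from aldehyde 3 and rejoins the route at target 12. Addition of 2-(1,3-dioxolan-2-yl)ethylmagnesium bromide to 3 (THF, 0 °C) should give the racemic alcohol (13Z,16Z,19Z)-1-(1,3-dioxolan-2-yl)docosa-13,16,19-trien-3-ol F1. Dess–Martin oxidation should give the keto acetal (13Z,16Z,19Z)-1-(1,3-dioxolan-2-yl)docosa-13,16,19-trien-3-one F2. Acetal hydrolysis and Paal–Knorr condensation in one pot (NH4OAc, aq. AcOH, THF, 60 °C) should give 2-[(10Z,13Z,16Z)-nonadeca-10,13,16-trien-1-yl]-1H-pyrrole F3. Vilsmeier–Haack formylation of F3 at its free α-position (POCl3, DMF, 0 °C to rt; aq. NaOAc) should then give 12.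

Step 6. The aluminated carbinol may lose oxygen through an azafulvene and capture hydride, which would reduce it past the alcohol, and the free carbinol may oligomerise on work-up or standing. The fallback avoids the carbinol by changing the acyl derivative; it sets out from ester 10 and rejoins the route at target 12, bypassing steps 6 and 7. Saponification (LiOH, THF/MeOH/H2O, 60 °C; careful acidification in the cold) should give 5-[(10Z,13Z,16Z)-nonadeca-10,13,16-trien-1-yl]-1H-pyrrole-2-carboxylic acid F4. Carbodiimide coupling with N,O-dimethylhydroxylamine hydrochloride (EDC·HCl, HOBt, iPr2NEt, CH2Cl2) should give the Weinreb amide N-methoxy-N-methyl-5-[(10Z,13Z,16Z)-nonadeca-10,13,16-trien-1-yl]-1H-pyrrole-2-carboxamide F5. Reduction with LiAlH4 (THF, −20 to 0 °C) should stop at the chelated tetrahedral adduct, which should release 12 on aqueous work-up.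

Step 3. The enolisable aldimine may undergo aza-enolisation and aldol-type self-condensation while it forms in the presence of amine base and ammonium salt, or hydrolyse during concentration. The fallback makes the same imine by a salt-free, base-free aza-Wittig reaction; it sets out from aldehyde 3 and rejoins the route at imine 5. Staudinger reaction of methyl azidoacetate with PPh3 (THF, rt, loss of N2) should give methyl N-(triphenylphosphoranylidene)glycinate F6. Adding 3 (toluene, rt to 40 °C) should give 5 together with triphenylphosphine oxide, a weak ligand for silver that can be carried into step 4 without harm.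

**Further compounds**

F1 | step 4 | (13Z,16Z,19Z)-1-(1,3-dioxolan-2-yl)docosa-13,16,19-trien-3-ol (racemic) | CC/C=C\C/C=C\C/C=C\CCCCCCCCCC(O)CCC1OCCO1
F2 | step 4 | (13Z,16Z,19Z)-1-(1,3-dioxolan-2-yl)docosa-13,16,19-trien-3-one | CC/C=C\C/C=C\C/C=C\CCCCCCCCCC(=O)CCC1OCCO1
F3 | step 4 | 2-[(10Z,13Z,16Z)-nonadeca-10,13,16-trien-1-yl]-1H-pyrrole | CC/C=C\C/C=C\C/C=C\CCCCCCCCCc1ccc[nH]1
F4 | step 6 | 5-[(10Z,13Z,16Z)-nonadeca-10,13,16-trien-1-yl]-1H-pyrrole-2-carboxylic acid | CC/C=C\C/C=C\C/C=C\CCCCCCCCCc1ccc(C(=O)O)[nH]1
F5 | step 6 | N-methoxy-N-methyl-5-[(10Z,13Z,16Z)-nonadeca-10,13,16-trien-1-yl]-1H-pyrrole-2-carboxamide | CC/C=C\C/C=C\C/C=C\CCCCCCCCCc1ccc(C(=O)N(C)OC)[nH]1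
F6 | step 3 | methyl N-(triphenylphosphoranylidene)glycinate | COC(=O)CN=P(c1ccccc1)(c1ccccc1)c1ccccc1
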